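## Analysis of the target

Kuwanon E is a flavanone. A chroman-4-one (ring C: O1, C2, C3, C4, C4a, C8a) is fused to a phloroglucinol-type ring A (OH at C5 and C7) and carries at C2 a resorcinol ring B (OH at C2' and C4') with an (E)-geranyl chain at C5'. C2 is the only stereocentre and is (S), so there is no relative configuration to control. It is a benzylic ether carbon next to an enolisable C3 methylene, and it is easily lost: base opens the C2–O1 bond to the chalcone, and a free C2' or C4' phenoxide can expel O1 through a quinone methide. The other sensitive groups are the four phenols and the geranyl diene, whose proximal alkene sits ortho to the C4' hydroxyl and closes to a chroman under protic or Lewis acid. The real difficulty is ring B, which reads C1' (carbon), C2' (O), C3' (H), C4' (O), C5' (geranyl), C6' (H). Alkylation of a resorcinol goes to oxygen or to C3', between the two oxygens, and ring A of any flavanone intermediate is the more nucleophilic arene, so geranyl cannot be put on C5' late by substitution. The strategy rests on this ring B pattern: carbon, free OH, H, protected O, carbon, H around the ring is what a vinylketene and an ynol ether give, with no regiochemical choice left open. Ring B is therefore assembled from acyclic pieces that already carry geranyl (future C5') and the C2 carbinol from the chiral pool (on future C1'). Ring A is attached afterwards as a fluoroaryl ketone, and ring C is closed through O1–C8a, a bond whose formation does not touch C2.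

## Retrosynthetic reasoning

**28 from 27.** The last operation is limited to removing four identical acetal ethers from 27. Acetals are chosen for all four phenols because they survive organolithium, fluoride and alkoxide chemistry, and their cleavage needs only dilute acid, the mildest conditions under which the geranyl group next to O4' has a chance.

**27 from 26 (cut O1–C8a).** Ring C is opened at the aryl–oxygen bond, not at C2–O1. Cutting C2–O1 would mean a substitution at a benzylic carbon activated by two oxygens (ionisation, loss of configuration) or a conjugate addition to a chalcone (configuration set anew). Cutting O1–C8a leaves the C2–O bond of 26 intact, so the (S) centre is carried through with retention. The forward step is an intramolecular SNAr of the C2 alkoxide on a fluorine ortho to the C4 ketone.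

**26 from 25, and 25 from 20 and 24 (cut C4–C4a).** The aryl ketone is made from an N-methoxy-N-methylamide (20) and a ring A aryllithium (24), which stops cleanly at the ketone. 24 comes from bromide 23, made from 21 through 22. The bromine fixes the metalation site next to fluorine; deprotonation of 22 could also occur between the two oxygens.

**20 from 19, 19 from 18, 18 from 17.** These are adjustments only. The ester of 19 becomes the amide. The silyl group that the annulation leaves on O4' in 17 is exchanged for an acetal (via 18), so that no phenol on ring B is free, or fluoride-labile, when the carbinol is unmasked and cyclised under base.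

**17 from 9 and 12 (key disconnection).** Ring B is cut at C1'–C2', C2'–C3' and C4'–C5'. The fourth new ring bond, C5'–C6', comes from the 1,2-shift that turns diazo ketone 9 into vinylketene 13. The six ring carbons then are the carbonyl carbon of 9 (C2'), the two carbons of 12 (C3', C4'), the diazo carbon with its geranyl group (C5') and the two alkene carbons of the enone (C6', C1'). Nothing is substituted on a preformed arene, so the pattern that resists electrophilic chemistry is written into the connectivity of 9. The forward step has to achieve a clean Wolff shift, a regiospecific [2+2] addition (14), ring opening (15) and a six-electron closure (16) in one flask.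

**9 from 7, and 7 from 6 and 3.** The diazo group is put on the α'-carbon of enone 7 by activation and diazo transfer. The enone is cut at its C=C bond into ketophosphonate 6 and aldehyde 3, a mild olefination that tolerates the α-silyloxy aldehyde.

**6 from 4 and 5; 3 from 2 and 1; 12 from 10 via 11.** Geranyl is attached to 4 at its terminal carbon by dianion alkylation with 5. The aldehyde comes from 1 by silylation (2) and half-reduction of the ester next to the silyloxy group; the carbinol carbon of 1 becomes C2 and its oxygen becomes O1. The ynol ether 12 is made from 10 by oxygenation (11) and O-silylation.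

## Alternatives that were turned down

**Alternative 1: rings A and C by [2+2+2] cyclotrimerisation.** The disconnection cuts C4a–C8a, C5–C6 and C7–C8. In the forward step the tethered diyne A1 (an ethynyl ether on the C2 oxygen and a tert-butoxy ynone on C4) and tert-butoxyethyne A2 combine on a cationic monovalent rhodium catalyst carrying a chiral bisphosphine to give the di-tert-butyl bis-MOM flavanone A3.
- In its favour: two rings form in one step, both ring A oxygens are placed by the alkynes, and no ring A building block or SNAr is needed. On convergence for rings A and C it is stronger than the chosen route.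
- Against: A1 must already contain ring B with geranyl at C5', so the hardest part of the target is left to classical resorcinol chemistry.
- Against: A1 is fragile. It is a 1-alkynyl ether of a doubly oxygen-activated benzylic alcohol, a class that rearranges sigmatropically on gentle warming, and it carries a tert-butoxy ynone that can lose its alkyl group to an acylketene.
- Against: the orientation of A2 (oxygen at C7, not C6) has only an electronic bias, and the geranyl alkenes can compete as the third partner.
- Against: the aryl tert-butyl ethers of A3 need much stronger acid than acetals, which the geranyl group next to O4' is unlikely to survive.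
- The chosen route spends more steps on rings A and C but builds ring B itself and ends with a mild deprotection.

**Alternative 2: oxidative C–H cyclisation of an aryl benzyl ether.** The disconnection is C2–C3. A quinone oxidant takes hydride from the benzylic CH2 of the enol acetate A4, and the enol acetate carbon closes on the oxocarbenium ion, paired with a chiral phosphate, to give the bromoflavanone A5. Geranyl would then be attached at C5' by cross-coupling.
- In its favour: it is the shortest access to the flavanone core from simple acetophenone and benzyl halide pieces. Bromine goes to C5' of a 2,4-dialkoxybenzyl unit by ordinary substitution, so on placing a handle at C5' it is as strong as the chosen route.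
- Against: the rings of A4 are polyalkoxyarenes that the oxidant attacks directly.
- Against: A5 still has a C2–H that is at least as easily abstracted, and the same kind of oxidant is the standard reagent for dehydrogenating flavanones to flavones.
- Against: enantiocontrol by ion pairing to a planar aryl-oxocarbenium ion is unproven for this ring size and substitution.
- Against: the late sp2–sp3 coupling must deliver geranyl without allylic transposition on a base-sensitive flavanone.
- The chosen route needs no enantioselective step, because C2 comes from 1, and it brings geranyl in as an intact allylic unit at the start.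

**Alternative 3: ortho-quinone methide oxa-Diels–Alder.** The disconnection cuts O1–C2 and C3–C4. The salicylaldehyde acetal A6 ionises under a chiral Brønsted acid to a methoxy-substituted quinone methide cation, which adds the ring B styrene A7 to give the 2,4-cis 4-methoxyflavan A8.
- In its favour: it is convergent and catalytic, and all phenols are silyl ethers, so the final deprotection is by fluoride. On that point it is gentler to the geranyl group than the acid step of the chosen route.
- Against: A7 again presupposes ring B with geranyl at C5', so the central problem is not addressed.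
- Against: a cationic heterodiene and a strong acid meet two trisubstituted alkenes, which can act as competing dienophiles or start cation–olefin cyclisation.
- Against: A8 is at the wrong oxidation level at C4. Turning the methyl ether into the ketone is a benzylic oxidation on a tetra-silyloxy flavan that also has a benzylic C2–H.
- Against: two stereocentres are set where one is kept.
- The chosen route reaches the C4 ketone directly, and its one stereocentre is never made or broken at carbon.

Key step: step 7

## Remarks before the steps

- Geranyl stands for (2E)-3,7-dimethylocta-2,6-dien-1-yl, TBS for tert-butyldimethylsilyl, TIPS for triisopropylsilyl, MOM for methoxymethyl.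
- Assumption: ynol ether 12 is not taken as a stock chemical; it is made in step 6 and used fresh.
- Conjugate bases formed by simple deprotonation (lithium acetylide, the phosphonate dianion, enolates, the alkoxide of 26) are treated as their parent compounds and carry no number.

## Route

Step 1
Reactants: 1 dimethyl (S)-malate
Product: 2 dimethyl (2S)-2-[(tert-butyldimethylsilyl)oxy]butanedioate
Conditions: TBSCl, imidazole, DMF, rt
Reagents that add atoms: tert-butyldimethylsilyl chloride, CC(C)(C)[Si](C)(C)Cl
Why: Imidazole-mediated silylation of the secondary alcohol masks the oxygen that will become O1 before hydride and enolate chemistry; the stereocentre is not involved.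

Step 2
Reactants: 2 dimethyl (2S)-2-[(tert-butyldimethylsilyl)oxy]butanedioate
Product: 3 methyl (3S)-3-[(tert-butyldimethylsilyl)oxy]-4-oxobutanoate
Conditions: i-Bu2AlH (1.05 equiv), CH2Cl2, −78 °C; Rochelle salt work-up
Reagents that add atoms: none
Why: Half-reduction of a diester: the ester flanked by the silyloxy group is the more electrophilic and its tetrahedral aluminium alkoxide is held by the α-oxygen, so one equivalent of hydride at −78 °C should stop at the aldehyde there and leave the remote ester. The aldehyde is set free only on cold work-up, which protects the α-stereocentre.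

Step 3
Reactants: 4 dimethyl (2-oxopropyl)phosphonate, 5 geranyl bromide
Product: 6 dimethyl [(5E)-6,10-dimethyl-2-oxoundeca-5,9-dien-1-yl]phosphonate
Conditions: NaH, THF, 0 °C; n-BuLi, −78 °C; then 5, −78 to 0 °C
Reagents that add atoms: none
Why: γ-Alkylation of a β-ketophosphonate dianion: the second deprotonation gives the more reactive terminal carbanion, which displaces the primary allylic bromide by SN2 with the (E)-alkene unchanged.

Step 4
Reactants: 6 dimethyl [(5E)-6,10-dimethyl-2-oxoundeca-5,9-dien-1-yl]phosphonate, 3 methyl (3S)-3-[(tert-butyldimethylsilyl)oxy]-4-oxobutanoate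
Product: 7 methyl (3S,4E,9E)-3-[(tert-butyldimethylsilyl)oxy]-10,14-dimethyl-6-oxopentadeca-4,9,13-trienoate
Conditions: LiCl, i-Pr2NEt, MeCN, 0 °C to rt
Reagents that add atoms: none
Why: Horner–Wadsworth–Emmons olefination under Masamune–Roush conditions gives the (E)-enone and is mild enough not to epimerise the α-silyloxy aldehyde or eliminate the β-silyloxy ester.

Step 5
Reactants: 7 methyl (3S,4E,9E)-3-[(tert-butyldimethylsilyl)oxy]-10,14-dimethyl-6-oxopentadeca-4,9,13-trienoate
Product: 9 methyl (3S,4E,9E)-3-[(tert-butyldimethylsilyl)oxy]-7-diazo-10,14-dimethyl-6-oxopentadeca-4,9,13-trienoate, via trifluoroacetyl diketone 8 (not isolated)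
Conditions: LiN(SiMe3)2, THF, −78 °C; CF3CO2CH2CF3; then MsN3, Et3N, H2O, MeCN, rt
Reagents that add atoms: methanesulfonyl azide, CS(=O)(=O)N=[N+]=[N-]; 2,2,2-trifluoroethyl trifluoroacetate, O=C(OCC(F)(F)F)C(F)(F)F (its acyl group sits in 8 only)
Why: Detrifluoroacetylative diazo transfer: kinetic α'-enolisation of the enone (the ketone CH2 is far more acidic than the ester CH2), C-trifluoroacetylation to 8, then azide transfer to the activated dicarbonyl with loss of the trifluoroacetyl group as the sulfonamide. This is the established route to α'-diazo enones, which direct diazo transfer does not give.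

Step 6
Reactants: 10 acetylene
Product: 12 (triisopropylsilyloxy)ethyne, via lithium ethynolate 11 (not isolated)
Conditions: n-BuLi, THF, −78 °C; t-BuOOLi (from t-BuOOH and LiN(SiMe3)2), −78 to 0 °C; i-Pr3SiOTf, −78 °C
Reagents that add atoms: tert-butyl hydroperoxide, CC(C)(C)OO; triisopropylsilyl trifluoromethanesulfonate, CC(C)[Si](C(C)C)(C(C)C)OS(=O)(=O)C(F)(F)F
Why: Electrophilic oxygenation of an alkynyllithium by lithium tert-butyl peroxide gives the ynolate 11, which a hindered silyl triflate should trap on oxygen at −78 °C, as silicon electrophiles do with enolates. The three isopropyl groups slow the 1,3-shift to the silylketene; the product is distilled cold and used at once.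

Step 7
Reactants: 9 methyl (3S,4E,9E)-3-[(tert-butyldimethylsilyl)oxy]-7-diazo-10,14-dimethyl-6-oxopentadeca-4,9,13-trienoate, 12 (triisopropylsilyloxy)ethyne
Product: 17 methyl (3S)-3-[(tert-butyldimethylsilyl)oxy]-3-{5-geranyl-2-hydroxy-4-[(triisopropylsilyl)oxy]phenyl}propanoate, via vinylketene 13 (not isolated), via cyclobutenone 14 (not isolated), via dienylketene 15 (not isolated), via cyclohexadienone 16 (not isolated)
Conditions: 12 (2 equiv), hν (300 nm, Pyrex), ClCH2CH2Cl, rt; then 80 °C
Reagents that add atoms: none
Why: Photochemical Wolff rearrangement expels nitrogen and shifts the alkenyl group from the carbonyl carbon to the diazo carbon (this makes C5'–C6'), giving vinylketene 13 with geranyl on the ketene α-carbon. The nucleophilic terminal carbon of 12 attacks the ketene carbonyl carbon and the four-membered ring closes to cyclobutenone 14 (C2'–C3' and C4'–C5'), a regiospecific [2+2] cycloaddition. Reversible four-electron conrotatory opening of 14 gives dienylketene 15, of which only the isomer with the alkenyl group on the ketene side can go on; thermal six-electron disrotatory electrocyclisation then forms C1'–C2' and closes ring B as dienone 16, which tautomerises to phenol 17. The closest known reaction type is the Danheiser benzannulation in its photochemical α-diazo ketone form with siloxyalkynes, which gives resorcinol monosilyl ethers. No stereocentre is created: the sp3 centres of 14 and 16 are lost on ring opening and aromatisation, and the carbinol carbon, insulated from the π system, should keep its (S) configuration. The selectivity that matters is regiochemistry, and it is fixed by the polarity of the partners: the ketene carbon becomes C2' (free OH), the alkyne carbons C3' (H) and C4' (OSi), and the geranyl-bearing carbon C5'. Chemoselectivity for the ynol ether over the two trisubstituted alkenes of the geranyl chain rests on its much higher nucleophilicity and its use in excess; light-induced E/Z isomerisation of the enone is harmless because both isomers lead to the same arene.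

Step 8
Reactants: 17 methyl (3S)-3-[(tert-butyldimethylsilyl)oxy]-3-{5-geranyl-2-hydroxy-4-[(triisopropylsilyl)oxy]phenyl}propanoate
Product: 18 methyl (3S)-3-[(tert-butyldimethylsilyl)oxy]-3-(5-geranyl-2,4-dihydroxyphenyl)propanoate
Conditions: Bu4NF (1.1 equiv), AcOH, THF, 0 °C
Reagents that add atoms: none
Why: Fluoride cleaves an aryl silyl ether (phenoxide leaving group) far faster than a hindered secondary alkyl TBS ether, so buffered fluoride at 0 °C should free O4' only. The exchange is made here because an O4' that is free or fluoride-labile would not survive the later base-mediated ring closure.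

Step 9
Reactants: 18 methyl (3S)-3-[(tert-butyldimethylsilyl)oxy]-3-(5-geranyl-2,4-dihydroxyphenyl)propanoate
Product: 19 methyl (3S)-3-[(tert-butyldimethylsilyl)oxy]-3-[5-geranyl-2,4-bis(methoxymethoxy)phenyl]propanoate
Conditions: MOMCl, i-Pr2NEt, CH2Cl2, 0 °C to rt
Reagents that add atoms: chloromethyl methyl ether, COCCl
Why: O-Alkylation of both phenols gives base-stable acetals that match those planned for ring A; with O2' and O4' capped, quinone methide formation at the benzylic carbon is blocked.

Step 10
Reactants: 19 methyl (3S)-3-[(tert-butyldimethylsilyl)oxy]-3-[5-geranyl-2,4-bis(methoxymethoxy)phenyl]propanoate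
Product: 20 (3S)-3-[(tert-butyldimethylsilyl)oxy]-3-[5-geranyl-2,4-bis(methoxymethoxy)phenyl]-N-methoxy-N-methylpropanamide
Conditions: MeNH(OMe)·HCl, i-PrMgCl, THF, −20 to 0 °C
Reagents that add atoms: N,O-dimethylhydroxylamine hydrochloride, CNOC.Cl
Why: Direct aminolysis of the methyl ester by the magnesium amide gives the Weinreb amide in one step; the low temperature keeps the β-silyloxy group from eliminating.

Step 11
Reactants: 21 5-fluororesorcinol
Product: 22 1-fluoro-3,5-bis(methoxymethoxy)benzene
Conditions: MOMCl, i-Pr2NEt, CH2Cl2, 0 °C to rt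
Reagents that add atoms: chloromethyl methyl ether, COCCl
Why: Standard acetal protection of both phenols, which must withstand organolithium and alkoxide chemistry and come off together with the ring B acetals.

Step 12
Reactants: 22 1-fluoro-3,5-bis(methoxymethoxy)benzene
Product: 23 2-bromo-1-fluoro-3,5-bis(methoxymethoxy)benzene
Conditions: NBS, MeCN, 0 °C
Reagents that add atoms: N-bromosuccinimide, O=C1CCC(=O)N1Br
Why: Electrophilic bromination of a 1,3-dialkoxyarene goes para to one alkoxy group and ortho to the other, that is next to fluorine, and avoids the hindered carbon between the two oxygens. This fixes the metalation site, which direct deprotonation would leave open.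

Step 13
Reactants: 23 2-bromo-1-fluoro-3,5-bis(methoxymethoxy)benzene, 20 (3S)-3-[(tert-butyldimethylsilyl)oxy]-3-[5-geranyl-2,4-bis(methoxymethoxy)phenyl]-N-methoxy-N-methylpropanamide
Product: 25 (3S)-3-[(tert-butyldimethylsilyl)oxy]-1-[2-fluoro-4,6-bis(methoxymethoxy)phenyl]-3-[5-geranyl-2,4-bis(methoxymethoxy)phenyl]propan-1-one, via aryllithium 24 (not isolated)
Conditions: n-BuLi, THF, −78 °C; then 20, −78 to −50 °C; aq. NH4Cl
Reagents that add atoms: none
Why: Bromine–lithium exchange at −78 °C gives aryllithium 24, held by the ortho acetal oxygen and kept cold so that LiF is not lost to an aryne. Addition to the Weinreb amide stops at the chelated tetrahedral intermediate, so the ketone appears only on quench and is not attacked twice.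

Step 14
Reactants: 25 (3S)-3-[(tert-butyldimethylsilyl)oxy]-1-[2-fluoro-4,6-bis(methoxymethoxy)phenyl]-3-[5-geranyl-2,4-bis(methoxymethoxy)phenyl]propan-1-one
Product: 26 (3S)-1-[2-fluoro-4,6-bis(methoxymethoxy)phenyl]-3-[5-geranyl-2,4-bis(methoxymethoxy)phenyl]-3-hydroxypropan-1-one
Conditions: Bu4NF, AcOH, THF, 0 °C to rt
Reagents that add atoms: none
Why: Buffered fluoride removes the secondary TBS ether; acetic acid keeps the medium near neutral so that the β-hydroxy ketone should neither eliminate nor cleave by retro-aldol reaction, and the aryl acetals are inert.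

Step 15
Reactants: 26 (3S)-1-[2-fluoro-4,6-bis(methoxymethoxy)phenyl]-3-[5-geranyl-2,4-bis(methoxymethoxy)phenyl]-3-hydroxypropan-1-one
Product: 27 (2S)-2-[5-geranyl-2,4-bis(methoxymethoxy)phenyl]-5,7-bis(methoxymethoxy)-2,3-dihydro-4H-chromen-4-one
Conditions: NaH (1.0 equiv), THF–DMF, 0 °C to rt
Reagents that add atoms: none
Why: Intramolecular SNAr: the alkoxide attacks the fluorine-bearing carbon ortho to the ketone (the carbonyl stabilises the Meisenheimer intermediate, fluoride is the best leaving group) and closes the six-membered ring C through O1–C8a. The C2–O bond is never broken, so the (S) configuration is retained; one equivalent of base at low temperature limits retro-aldol cleavage and enolisation of the product.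

Step 16
Reactants: 27 (2S)-2-[5-geranyl-2,4-bis(methoxymethoxy)phenyl]-5,7-bis(methoxymethoxy)-2,3-dihydro-4H-chromen-4-one
Product: 28 kuwanon E, (2S)-2-(5-geranyl-2,4-dihydroxyphenyl)-5,7-dihydroxy-2,3-dihydro-4H-chromen-4-one
Conditions: 3 M HCl, MeOH, 50 °C
Reagents that add atoms: none
Why: Acid-catalysed acetal exchange with the solvent removes the four MOM groups as the dimethyl acetal of formaldehyde. Dilute methanolic acid is the mild end of the conditions used for prenylated flavanones, and C2 is configurationally stable in acid.

## Compound list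

1 | dimethyl (S)-malate | COC(=O)C[C@H](O)C(=O)OC | starting material
2 | dimethyl (2S)-2-[(tert-butyldimethylsilyl)oxy]butanedioate | COC(=O)C[C@H](O[Si](C)(C)C(C)(C)C)C(=O)OC | intermediate
3 | methyl (3S)-3-[(tert-butyldimethylsilyl)oxy]-4-oxobutanoate | COC(=O)C[C@H](O[Si](C)(C)C(C)(C)C)C=O | intermediate
4 | dimethyl (2-oxopropyl)phosphonate | CC(=O)CP(=O)(OC)OC | starting material
5 | geranyl bromide, (2E)-1-bromo-3,7-dimethylocta-2,6-diene | CC(C)=CCC/C(C)=C/CBr | starting material
6 | dimethyl [(5E)-6,10-dimethyl-2-oxoundeca-5,9-dien-1-yl]phosphonate | CC(C)=CCC/C(C)=C/CCC(=O)CP(=O)(OC)OC | intermediate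
7 | methyl (3S,4E,9E)-3-[(tert-butyldimethylsilyl)oxy]-10,14-dimethyl-6-oxopentadeca-4,9,13-trienoate | CC(C)=CCC/C(C)=C/CCC(=O)/C=C/[C@@H](O[Si](C)(C)C(C)(C)C)CC(=O)OC | intermediate
8 | methyl (3S,4E,9E)-3-[(tert-butyldimethylsilyl)oxy]-10,14-dimethyl-6-oxo-7-(trifluoroacetyl)pentadeca-4,9,13-trienoate (both C7 epimers, largely enolised) | CC(C)=CCC/C(C)=C/CC(C(=O)C(F)(F)F)C(=O)/C=C/[C@@H](O[Si](C)(C)C(C)(C)C)CC(=O)OC | intermediate
9 | methyl (3S,4E,9E)-3-[(tert-butyldimethylsilyl)oxy]-7-diazo-10,14-dimethyl-6-oxopentadeca-4,9,13-trienoate | CC(C)=CCC/C(C)=C/CC(=[N+]=[N-])C(=O)/C=C/[C@@H](O[Si](C)(C)C(C)(C)C)CC(=O)OC | intermediate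
10 | acetylene | C#C | starting material
11 | lithium ethynolate | [Li+].[O-]C#C | intermediate
12 | (triisopropylsilyloxy)ethyne | C#CO[Si](C(C)C)(C(C)C)C(C)C | intermediate
13 | methyl (3S,4E)-3-[(tert-butyldimethylsilyl)oxy]-6-geranyl-7-oxohepta-4,6-dienoate (vinylketene) | CC(C)=CCC/C(C)=C/CC(=C=O)/C=C/[C@@H](O[Si](C)(C)C(C)(C)C)CC(=O)OC | intermediate
14 | methyl (3S,4E)-3-[(tert-butyldimethylsilyl)oxy]-5-{1-geranyl-4-oxo-2-[(triisopropylsilyl)oxy]cyclobut-2-en-1-yl}pent-4-enoate (both epimers at the ring carbon) | CC(C)=CCC/C(C)=C/CC1(/C=C/[C@@H](O[Si](C)(C)C(C)(C)C)CC(=O)OC)C(=O)C=C1O[Si](C(C)C)(C(C)C)C(C)C | intermediate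
15 | methyl (3S,4E,6E)-3-[(tert-butyldimethylsilyl)oxy]-6-geranyl-9-oxo-7-[(triisopropylsilyl)oxy]nona-4,6,8-trienoate (dienylketene, alkenyl group cis to the ketene) | CC(C)=CCC/C(C)=C/C/C(/C=C/[C@@H](O[Si](C)(C)C(C)(C)C)CC(=O)OC)=C(/C=C=O)O[Si](C(C)C)(C(C)C)C(C)C | intermediate
16 | methyl (3S)-3-[(tert-butyldimethylsilyl)oxy]-3-{3-geranyl-6-oxo-4-[(triisopropylsilyl)oxy]cyclohexa-2,4-dien-1-yl}propanoate (both epimers at ring C1) | CC(C)=CCC/C(C)=C/CC1=CC([C@@H](O[Si](C)(C)C(C)(C)C)CC(=O)OC)C(=O)C=C1O[Si](C(C)C)(C(C)C)C(C)C | intermediate
17 | methyl (3S)-3-[(tert-butyldimethylsilyl)oxy]-3-{5-geranyl-2-hydroxy-4-[(triisopropylsilyl)oxy]phenyl}propanoate | CC(C)=CCC/C(C)=C/Cc1cc([C@@H](O[Si](C)(C)C(C)(C)C)CC(=O)OC)c(O)cc1O[Si](C(C)C)(C(C)C)C(C)C | intermediate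
18 | methyl (3S)-3-[(tert-butyldimethylsilyl)oxy]-3-(5-geranyl-2,4-dihydroxyphenyl)propanoate | CC(C)=CCC/C(C)=C/Cc1cc([C@@H](O[Si](C)(C)C(C)(C)C)CC(=O)OC)c(O)cc1O | intermediate
19 | methyl (3S)-3-[(tert-butyldimethylsilyl)oxy]-3-[5-geranyl-2,4-bis(methoxymethoxy)phenyl]propanoate | CC(C)=CCC/C(C)=C/Cc1cc([C@@H](O[Si](C)(C)C(C)(C)C)CC(=O)OC)c(OCOC)cc1OCOC | intermediate
20 | (3S)-3-[(tert-butyldimethylsilyl)oxy]-3-[5-geranyl-2,4-bis(methoxymethoxy)phenyl]-N-methoxy-N-methylpropanamide | CC(C)=CCC/C(C)=C/Cc1cc([C@@H](O[Si](C)(C)C(C)(C)C)CC(=O)N(C)OC)c(OCOC)cc1OCOC | intermediate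
21 | 5-fluororesorcinol | Oc1cc(O)cc(F)c1 | starting material
22 | 1-fluoro-3,5-bis(methoxymethoxy)benzene | COCOc1cc(F)cc(OCOC)c1 | intermediate
23 | 2-bromo-1-fluoro-3,5-bis(methoxymethoxy)benzene | COCOc1cc(F)c(Br)c(OCOC)c1 | intermediate
24 | [2-fluoro-4,6-bis(methoxymethoxy)phenyl]lithium | COCOc1cc(F)c([Li])c(OCOC)c1 | intermediate
25 | (3S)-3-[(tert-butyldimethylsilyl)oxy]-1-[2-fluoro-4,6-bis(methoxymethoxy)phenyl]-3-[5-geranyl-2,4-bis(methoxymethoxy)phenyl]propan-1-one | CC(C)=CCC/C(C)=C/Cc1cc([C@@H](O[Si](C)(C)C(C)(C)C)CC(=O)c2c(F)cc(OCOC)cc2OCOC)c(OCOC)cc1OCOC | intermediate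
26 | (3S)-1-[2-fluoro-4,6-bis(methoxymethoxy)phenyl]-3-[5-geranyl-2,4-bis(methoxymethoxy)phenyl]-3-hydroxypropan-1-one | CC(C)=CCC/C(C)=C/Cc1cc([C@@H](O)CC(=O)c2c(F)cc(OCOC)cc2OCOC)c(OCOC)cc1OCOC | intermediate
27 | (2S)-2-[5-geranyl-2,4-bis(methoxymethoxy)phenyl]-5,7-bis(methoxymethoxy)-2,3-dihydro-4H-chromen-4-one | CC(C)=CCC/C(C)=C/Cc1cc([C@@H]2CC(=O)c3c(OCOC)cc(OCOC)cc3O2)c(OCOC)cc1OCOC | intermediate
28 | kuwanon E, (2S)-2-{5-[(2E)-3,7-dimethylocta-2,6-dien-1-yl]-2,4-dihydroxyphenyl}-5,7-dihydroxy-2,3-dihydro-4H-chromen-4-one | CC(C)=CCC/C(C)=C/Cc1cc([C@@H]2CC(=O)c3c(O)cc(O)cc3O2)c(O)cc1O | target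

## Step count

Total: 16 steps. Longest linear sequence: 12 steps (1, 2, 4, 5, 7, 8, 9, 10, 13, 14, 15, 16), from 1 to 28. Steps 3, 6, 11 and 12 prepare the side branches.

## Least certain steps

**Step 7 (key step).** The most likely failure is at the start of the cascade. The diazo carbon carries an alkyl group, so less of the diazo ketone is in the s-Z conformation from which the shift is concerted than for a diazomethyl ketone. The part that reacts as a free carbene can take a 1,2-hydride shift from the adjacent allylic CH2 instead of rearranging, and the ketene is then never formed. A second weakness is a sluggish thermal stage that leaves the cyclobutenone unopened; longer heating answers that.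

Fallback: the alkyl group is taken off the diazo carbon and geranyl is attached after the annulation. The fallback sets out from aldehyde 3 and comes back at 17.
- Olefination of 3 with dimethyl (3-diazo-2-oxopropyl)phosphonate F1 under the conditions of step 4 gives methyl (3S,4E)-3-[(tert-butyldimethylsilyl)oxy]-7-diazo-6-oxohept-4-enoate F2, a diazomethyl enone of the class for which the photochemical annulation is best behaved.
- Irradiation of F2 with 12 as in step 7 gives methyl (3S)-3-[(tert-butyldimethylsilyl)oxy]-3-{2-hydroxy-4-[(triisopropylsilyl)oxy]phenyl}propanoate F3.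
- NBS brominates F3 para to the free hydroxyl, giving methyl (3S)-3-{5-bromo-2-hydroxy-4-[(triisopropylsilyl)oxy]phenyl}-3-[(tert-butyldimethylsilyl)oxy]propanoate F4.
- Stille coupling of F4 with tributyl(geranyl)stannane F5 (from 5 and Bu3SnLi), catalysed by Pd(PPh3)4 (zerovalent palladium) in DMF at 80 °C, gives 17.
- The price is an allyl transfer that must take place at the unsubstituted terminus of the geranyl unit.

**Step 6.** Silylation of the parent ynolate may go to carbon as well as to oxygen, because its carbon terminus carries no substituent. The product can also isomerise by a 1,3-silyl shift to the silylketene on warming, and it is volatile. Either process removes the ketenophile of step 7.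

Fallback: ring B is taken from an arene, not built by annulation. The fallback sets out from 5 and comes back at 19.
- 1,5-Dibromo-2,4-bis(methoxymethoxy)benzene F6 is made by putting two MOM groups on the commercial dibromodiol.
- Single bromine–lithium exchange on F6 (n-BuLi, THF, −78 °C), CuBr·SMe2 and then 5 give 1-bromo-5-geranyl-2,4-bis(methoxymethoxy)benzene F7.
- A second exchange and DMF give 5-geranyl-2,4-bis(methoxymethoxy)benzaldehyde F8.
- An enantioselective Mukaiyama acetate aldol reaction gives methyl (3S)-3-[5-geranyl-2,4-bis(methoxymethoxy)phenyl]-3-hydroxypropanoate F9. It uses the trimethylsilyl ketene acetal of methyl acetate and Ti(OiPr)4 with a chiral binaphthol-derived ligand, and the O-silyl group is lost on work-up.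
- TBSCl and imidazole convert F9 into 19.
- This gives up the chiral pool origin of C2 and relies on catalyst control with a hindered, electron-rich aldehyde.

**Step 15.** The alkoxide of 26 is an aldolate of an electron-rich aldehyde and can fragment by retro-aldol cleavage, or lose the hydroxyl by β-elimination, in competition with ring closure. Recombination after cleavage, or base-induced opening of the product at C2–O1, would erode the configuration at C2.

Fallback: the ring is closed at the diketone level and C2 is set afterwards. The fallback sets out from 26 and comes back at 27.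
- Dess–Martin oxidation of 26 gives 1-[2-fluoro-4,6-bis(methoxymethoxy)phenyl]-3-[5-geranyl-2,4-bis(methoxymethoxy)phenyl]propane-1,3-dione F10.
- K2CO3 in DMF closes F10 through the enolate oxygen to 2-[5-geranyl-2,4-bis(methoxymethoxy)phenyl]-5,7-bis(methoxymethoxy)-4H-chromen-4-one F11. This is the standard chromone-forming SNAr, and it has no retro-aldol pathway.
- Enantioselective conjugate reduction of F11 with CuH, generated from Cu(OAc)2, a DTBM-SEGPHOS enantiomer chosen for (2S), (EtO)2MeSiH and t-BuOH in toluene, gives 27.
- The isolated trisubstituted alkenes of the geranyl chain are not substrates for CuH. The weak point is the rate of hydride delivery to a 2-aryl chromone with an ortho substituent.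

**Step 16.** Protonation of the geranyl alkene next to the newly freed C4' hydroxyl leads to chroman ring closure, and addition of the solvent or HCl to the trisubstituted alkenes is also possible. Both compete with acetal cleavage, the more so the longer the last MOM group takes.

Fallback: aprotic silyl transfer replaces protic solvolysis, so that no Brønsted acid meets the diene and the phenols appear only as silyl ethers. The fallback sets out from 27 and comes back at 28.
- Me3SiOTf and 2,2'-bipyridyl in CH2Cl2 at 0 °C convert the four aryl acetals into trimethylsilyl ethers, giving (2S)-2-[5-geranyl-2,4-bis(trimethylsilyloxy)phenyl]-5,7-bis(trimethylsilyloxy)-2,3-dihydro-4H-chromen-4-one F12.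
- F12 is hydrolysed to 28 by water at neutral pH.

## Further compounds

F1 | step 7 | dimethyl (3-diazo-2-oxopropyl)phosphonate | COP(=O)(CC(=O)C=[N+]=[N-])OC
F2 | step 7 | methyl (3S,4E)-3-[(tert-butyldimethylsilyl)oxy]-7-diazo-6-oxohept-4-enoate | [N-]=[N+]=CC(=O)/C=C/[C@@H](O[Si](C)(C)C(C)(C)C)CC(=O)OC
F3 | step 7 | methyl (3S)-3-[(tert-butyldimethylsilyl)oxy]-3-{2-hydroxy-4-[(triisopropylsilyl)oxy]phenyl}propanoate | c1cc([C@@H](O[Si](C)(C)C(C)(C)C)CC(=O)OC)c(O)cc1O[Si](C(C)C)(C(C)C)C(C)C
F4 | step 7 | methyl (3S)-3-{5-bromo-2-hydroxy-4-[(triisopropylsilyl)oxy]phenyl}-3-[(tert-butyldimethylsilyl)oxy]propanoate | Brc1cc([C@@H](O[Si](C)(C)C(C)(C)C)CC(=O)OC)c(O)cc1O[Si](C(C)C)(C(C)C)C(C)C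
F5 | step 7 | tributyl[(2E)-3,7-dimethylocta-2,6-dien-1-yl]stannane | CC(C)=CCC/C(C)=C/C[Sn](CCCC)(CCCC)CCCC
F6 | step 6 | 1,5-dibromo-2,4-bis(methoxymethoxy)benzene | Brc1cc(Br)c(OCOC)cc1OCOC
F7 | step 6 | 1-bromo-5-geranyl-2,4-bis(methoxymethoxy)benzene | CC(C)=CCC/C(C)=C/Cc1cc(Br)c(OCOC)cc1OCOC
F8 | step 6 | 5-geranyl-2,4-bis(methoxymethoxy)benzaldehyde | CC(C)=CCC/C(C)=C/Cc1cc(C=O)c(OCOC)cc1OCOC
F9 | step 6 | methyl (3S)-3-[5-geranyl-2,4-bis(methoxymethoxy)phenyl]-3-hydroxypropanoate | CC(C)=CCC/C(C)=C/Cc1cc([C@@H](O)CC(=O)OC)c(OCOC)cc1OCOC
F10 | step 15 | 1-[2-fluoro-4,6-bis(methoxymethoxy)phenyl]-3-[5-geranyl-2,4-bis(methoxymethoxy)phenyl]propane-1,3-dione | CC(C)=CCC/C(C)=C/Cc1cc(C(=O)CC(=O)c2c(F)cc(OCOC)cc2OCOC)c(OCOC)cc1OCOC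
F11 | step 15 | 2-[5-geranyl-2,4-bis(methoxymethoxy)phenyl]-5,7-bis(methoxymethoxy)-4H-chromen-4-one | CC(C)=CCC/C(C)=C/Cc1cc(-c2cc(=O)c3c(OCOC)cc(OCOC)cc3o2)c(OCOC)cc1OCOC
F12 | step 16 | (2S)-2-[5-geranyl-2,4-bis(trimethylsilyloxy)phenyl]-5,7-bis(trimethylsilyloxy)-2,3-dihydro-4H-chromen-4-one | CC(C)=CCC/C(C)=C/Cc1cc([C@@H]2CC(=O)c3c(O[Si](C)(C)C)cc(O[Si](C)(C)C)cc3O2)c(O[Si](C)(C)C)cc1O[Si](C)(C)C
A1 | alternative 1 | (5S)-1-tert-butoxy-5-(ethynyloxy)-5-[5-geranyl-2,4-bis(methoxymethoxy)phenyl]pent-1-yn-3-one | CC(C)=CCC/C(C)=C/Cc1cc([C@@H](OC#C)CC(=O)C#COC(C)(C)C)c(OCOC)cc1OCOC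
A2 | alternative 1 | tert-butoxyethyne | C#COC(C)(C)C
A3 | alternative 1 | (2S)-5,7-di-tert-butoxy-2-[5-geranyl-2,4-bis(methoxymethoxy)phenyl]-2,3-dihydro-4H-chromen-4-one | CC(C)=CCC/C(C)=C/Cc1cc([C@@H]2CC(=O)c3c(OC(C)(C)C)cc(OC(C)(C)C)cc3O2)c(OCOC)cc1OCOC
A4 | alternative 2 | 1-{2-[(5-bromo-2,4-bis(methoxymethoxy)phenyl)methoxy]-4,6-bis(methoxymethoxy)phenyl}ethenyl acetate | C=C(OC(C)=O)c1c(OCOC)cc(OCOC)cc1OCc1cc(Br)c(OCOC)cc1OCOC
A5 | alternative 2 | (2S)-2-[5-bromo-2,4-bis(methoxymethoxy)phenyl]-5,7-bis(methoxymethoxy)-2,3-dihydro-4H-chromen-4-one | Brc1cc([C@@H]2CC(=O)c3c(OCOC)cc(OCOC)cc3O2)c(OCOC)cc1OCOC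
A6 | alternative 3 | 3,5-bis[(tert-butyldimethylsilyl)oxy]-2-(dimethoxymethyl)phenol | COC(OC)c1c(O)cc(O[Si](C)(C)C(C)(C)C)cc1O[Si](C)(C)C(C)(C)C
A7 | alternative 3 | 1-ethenyl-5-geranyl-2,4-bis[(tert-butyldimethylsilyl)oxy]benzene | CC(C)=CCC/C(C)=C/Cc1cc(C=C)c(O[Si](C)(C)C(C)(C)C)cc1O[Si](C)(C)C(C)(C)C
A8 | alternative 3 | (2S,4S)-5,7-bis[(tert-butyldimethylsilyl)oxy]-2-{5-geranyl-2,4-bis[(tert-butyldimethylsilyl)oxy]phenyl}-4-methoxy-3,4-dihydro-2H-chromene (2,4-cis) | CC(C)=CCC/C(C)=C/Cc1cc([C@@H]2C[C@H](OC)c3c(O[Si](C)(C)C(C)(C)C)cc(O[Si](C)(C)C(C)(C)C)cc3O2)c(O[Si](C)(C)C(C)(C)C)cc1O[Si](C)(C)C(C)(C)C
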